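At early times the target outran its own losses: in the dawn run it climbed from 31.8 % at 10.0 s to 40.0 % at 15.0 s, then topped out near 50.0 % at 40.0 s and sank.

| flask | starting material | reagent | capture agent | temperature | remark | time |
|---|---|---|---|---|---|---|
| dawn | 0.074 M | 1.3 equiv | 0.011 M | 20 °C | run made earlier |  |
| noon | 0.17 M | 1.3 equiv | 0.011 M | 35 °C | run made earlier |  |
| green | 0.11 M | 1.30 equiv | 0.0110 M | 45 °C |  | 2.0 min |
| red | 0.11 M | 1.30 equiv | 0.0110 M | 25 °C |  | 2.0 min |

| run | time / s | target / % | starting material / % |
|---|---|---|---|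
| dawn | 10.0 | 31.8 | 57.4 |
| dawn | 15.0 | 40.0 | 45.4 |
| dawn | 25.0 | 48.3 | 32.8 |
| dawn | 40.0 | 50.0 | 20.2 |
| dawn | 60.0 | 47.6 | 12.7 |
| dawn | 80.0 | 43.4 | 8.4 |
| dawn | 90.0 | 40.8 | 7.4 |
| noon | 10.0 | 35.1 | 12.3 |
| noon | 15.0 | 30.9 | 6.4 |
| noon | 25.0 | 24.2 | 2.7 |
| noon | 40.0 | 17.5 | 0.2 |
| noon | 50.0 | 17.1 | 0.3 |
| noon | 60.0 | 15.1 | 0.6 |

(standard deviation of a reading: 0.5 percentage points)



1. which of the two there is more of at the end, green (target / isomer of the product)
2. which of the two there is more of at the end, red (target / isomer of the product)
3. target at the end, in percent of the starting material charged, green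
4. target at the end, in percent of the starting material charged, red

I compared feed and drain. In noon the target's fall slowed as the starting material neared its end, and I took noon's last reading, target 15.1 % with starting material 0.6 %, as a floor F. Let the excess be target minus F, falling first-order with rate constant λ. Late dawn readings gave 0.00782 s⁻¹, and early noon readings gave 0.0525 s⁻¹. Interpolating ln λ linearly in temperature gave 0.0148 s⁻¹ for red, so the half-time of the excess in red was 47.0 s.

Red is richer than dawn and warmer, so I started its excess from dawn's 48.3 % at 25.0 s, which gave target 23.3 % at 2.0 min. Extrapolating to green gave a half-time of 3.71 s, far shorter than 2.0 min, so I put green on the floor. Noon's last reading leaves 84.3 % in neither measured species; I booked that to the isomer of the product and expected it ahead in both.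

The forecast gave 12 % for green and 22 % for red, with the isomer of the product ahead in green and the isomer of the product in red: “The isomer dominates both”.

The flask gave target 15.0 % in green and 20.0 % in red, against 61.1 % and 66.6 % of the isomer of the product.

    starting material + reagent → open intermediate + released group (k = 1.00 M⁻¹ s⁻¹, Ea = 48.0 kJ mol⁻¹)
    open intermediate ⇌ target (K = 3.70, k = 3.54 s⁻¹, Ea = 73.0 kJ mol⁻¹, ΔH = −47.0 kJ mol⁻¹)
    open intermediate ⇌ isomer of the product (K = 18.0, k = 0.0857 s⁻¹, Ea = 67.0 kJ mol⁻¹, ΔH = −54.0 kJ mol⁻¹)
    open intermediate + capture agent → trapped intermediate (k = 1.17 M⁻¹ s⁻¹, Ea = 40.0 kJ mol⁻¹)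
    target → over-reaction product (k = 3.06 × 10⁻⁵ s⁻¹, Ea = 88.0 kJ mol⁻¹)
    (constants at 25 °C)

In red, the drain is the return of target to the open intermediate, a case of kinetic against thermodynamic control: without that return, red holds 97.4 % target, not 20.0 %. Carried from red's end to the same flask read at 8.0 min, my half-time of 47.0 s leaves 0.024 percentage points of excess over F, and that flask holds target 14.6 %.

The numbers in the tables were computed with constants of no real substance; the scatter is artificial.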